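The rate constants belong to no real substance; the run is a simulation.

A small charge of initiator, 85 mM against 1.7 M of free monomer, has to start every chain in maple and in elm, which are one recipe read at different times.

- maple: free monomer 1.7 M; initiator 85 mM; time 4.0 min
- elm: free monomer 1.7 M; initiator 85 mM; time 12 min

    free monomer + initiator → living end + monomer in chains (k1 = 0.00231 M⁻¹ s⁻¹)
    free monomer + living end → monomer in chains + living end, rate k2*[living end]*[free monomer] (k2 = 0.0893 M⁻¹ s⁻¹)
    2 living end → dead end (k3 = 0.0826 M⁻¹ s⁻¹)

- two of one species on the left: rate k times its square, two consumed each time
- the average divides the monomer in chains by the number of chains begun, living and dead together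
- run time (maple): 4.0 min

- which of the two ends with the longer chains by the average number of monomer units in a chain (chains begun, living or dead) ("neither" if they lie within 10 %) (maple / elm / neither)
- average number of monomer units in a chain (chains begun, living or dead) at the end, maple
- average number of monomer units in a chain (chains begun, living or dead) at the end, elm

Each chain begun uses one initiator, so the average is monomer in chains over initiator used. But [free monomer] stands in both the starting rate and the growing rate and cancels, so at any moment the units added per chain begun are one plus R·[living end]/[initiator], where R, the growth constant over the starting constant, is 38.7; this is the kinetic chain length.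

So I need [living end], and I solve it at both ends. At first it climbs at 3.34 × 10⁻⁴ M s⁻¹, but with the charges held its loss would balance that making at a plateau of 0.0450 M. The ramp would reach this in 2.24 min, shorter than maple's 4.0 min, so I join a straight ramp to a flat plateau, and I hold the charges in the making. Under the flat [living end] of this reckoning, [free monomer] falls pseudo-first-order.

By this reckoning maple uses 0.850 M of free monomer and begins 0.0519 M of chains, which gives 16.4. Elm uses 1.58 M and begins 0.0800 M, which gives 19.7. My choice is elm.

The forecast also chooses elm, with 14.2 for maple and 19.1 for elm, lower than my lengths, and its ground is that “initiation slows more than growth”.

The simulation gives 14.0 for maple and 19.0 for elm, so elm has the longer chains, as forecast. That choice turns to neither with longer reading: maple at 40.0 min stands at 20.4 and elm at 120 min at 20.5, within 10 %. Put to use on the end states, R gives maple, with 0.0265 M of living end and 0.0389 M of initiator, 27.3 units per chain then begun, and elm, with 0.0145 M and 0.0185 M, 31.2.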